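The oxane ring shows a secondary C–Br carbon next to the fully substituted O-bearing carbon (methyl, side chain), Br and chain trans-diequatorial: the imprint of anti addition of Br+ and a hydroxyl across an E-trisubstituted alkene. Everything rests on cutting that C–O bond. A vanadium bromoperoxidase performs the 6-endo bromoetherification of an open-chain tertiary allylic alcohol that already carries the bromocyclohexane, closing the oxane and setting both new stereocentres against a remote carbinol whose methyl and vinyl groups no small reagent tells apart. Both halves come from (S)-linalool: one gives the carbocycle by silicon-tethered bromocyclisation, the other an (E)-alkenyl iodide; a B-alkyl Suzuki coupling joins them.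

Key step: step 10

Assumption: (S)-(+)-linalool (coriandrol) is taken as a commercial, enantiomerically pure starting material. Both tertiary carbinol centres of the target map onto this same enantiomer.

Step 1
Reactants: 1 (S)-(+)-linalool
Product: 2 (S)-linalyl allyldimethylsilyl ether
Conditions: allyl(chloro)dimethylsilane, Et3N, DMAP (cat.), CH2Cl2, 0 °C to rt
Reagents that add atoms: allyl(chloro)dimethylsilane, C=CC[Si](C)(C)Cl
Why: Nucleophile-catalysed O-silylation works on this tertiary alcohol because the chlorosilane is as small as TMSCl, and the C–O bond of the stereocentre is not touched.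

Step 2
Reactants: 2 (S)-linalyl allyldimethylsilyl ether
Product: 3 (6S)-2,2,6-trimethyl-6-(4-methylpent-3-en-1-yl)-3,6-dihydro-2H-1,2-oxasiline
Conditions: Grubbs II (2 mol %), CH2Cl2 (0.01 M), 40 °C
Reagents that add atoms: none
Why: In this temporary silicon-tethered ring-closing metathesis the catalyst loads on the unhindered allylsilane alkene and closes the six-membered ring onto the vinyl group, while the trisubstituted alkene stays out because the cyclopentene closure known for free linalool needs an alkylidene on the hindered vinyl carbon and loses its hydroxyl acceleration once the oxygen is silylated.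

Step 3
Reactants: 3 (6S)-2,2,6-trimethyl-6-(4-methylpent-3-en-1-yl)-3,6-dihydro-2H-1,2-oxasiline
Product: 5 (1S,2R,4R)-4-bromo-1,3,3-trimethyl-2-vinylcyclohexan-1-ol (Br equatorial; vinyl equatorial; OH axial), via bromosilyl ether 4 (not isolated)
Conditions: BDSB (Et2SBr·SbCl5Br, 1.05 equiv), MeNO2 (0.02 M), −25 °C, 5 min; then sat. aq NaHCO3–MeOH, rt
Reagents that add atoms: bromodiethylsulfonium bromopentachloroantimonate (BDSB), CC[S+](Br)CC.Cl[Sb-](Cl)(Cl)(Cl)(Cl)Br
Why: Proposed new method: Br+ passes from the sulfonium salt to the most electron-rich alkene (trisubstituted; the ring alkene of 3 is only disubstituted, flanked by a quaternary centre and deactivated by the allylic C–O and the Si–O bond), and the tertiary carbon of the bromonium ion is attacked by the proximal sp2 carbon of the cyclic allylsiloxane through a six-membered chair, after which the β-silyl cation collapses by bromide attack on silicon to the vinyl group (SE2′), so the tether is spent as 4 and hydrolysed on work-up; because the electrophile is tied to the carbinol carbon it can only reach the alkene face syn to its own chain, which places vinyl cis to oxygen (vinyl equatorial, O axial), and the chair with equatorial bromine, reached through reversible Br+ transfer, sets CHBr; the closest known reaction types are the BDSB-initiated cation–π cyclisation of polyenes and the allylsilane-terminated (epoxide-initiated) cation–olefin cyclisation.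

Step 4
Reactants: 5 (1S,2R,4R)-4-bromo-1,3,3-trimethyl-2-vinylcyclohexan-1-ol
Product: 6 triethylsilyl ether of 5
Conditions: TESOTf, 2,6-lutidine, CH2Cl2, −78 °C to 0 °C
Reagents that add atoms: triethylsilyl triflate, CC[Si](CC)(CC)OS(=O)(=O)C(F)(F)F
Why: Silyl triflate/lutidine silylation is the standard way to cap a hindered tertiary (here axial) alcohol, it masks the one oxygen that could later compete for the bromonium ion, and no stereocentre is affected.

Step 5
Reactants: 1 (S)-(+)-linalool
Product: 8 (5S)-5-methyl-5-vinyltetrahydrofuran-2-ol (lactol form of the hydroxy aldehyde; anomer mixture), via secondary ozonide 7 (not isolated)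
Conditions: O3 (1 equiv, Sudan Red 7B end-point), CH2Cl2, −78 °C; then Me2S, −78 °C to rt
Reagents that add atoms: ozone, [O-][O+]=O
Why: In this chemoselective ozonolysis ozone attacks the electron-rich trisubstituted alkene much faster than the monosubstituted vinyl group, the dye marks the end-point, and the hydroxy aldehyde closes to the lactol without touching the carbinol centre.

Step 6
Reactants: 8 (5S)-5-methyl-5-vinyltetrahydrofuran-2-ol
Product: 9 (S)-3-methylhept-1-en-6-yn-3-ol
Conditions: Ohira–Bestmann reagent, K2CO3, MeOH, 0 °C to rt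
Reagents that add atoms: dimethyl (1-diazo-2-oxopropyl)phosphonate, COP(=O)(OC)C(=[N+]=[N-])C(C)=O
Why: The Seyferth–Gilbert homologation in the Ohira–Bestmann variant acts on the open hydroxy-aldehyde tautomer of the lactol under mild carbonate conditions that leave the tertiary allylic alcohol alone.

Step 7
Reactants: 9 (S)-3-methylhept-1-en-6-yn-3-ol
Product: 11 (S)-3-methyloct-1-en-6-yn-3-ol, via dilithiated alkynol 10 (not isolated)
Conditions: n-BuLi (2.1 equiv), THF, −78 °C to 0 °C; then MeI (1.1 equiv), 0 °C to rt; aq NH4Cl
Reagents that add atoms: iodomethane, CI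
Why: In this acetylide alkylation the acetylide carbon of the dianion is far more nucleophilic towards MeI than the hindered tertiary lithium alkoxide, so only C-methylation is expected.

Step 8
Reactants: 11 (S)-3-methyloct-1-en-6-yn-3-ol
Product: 13 (3S,6E)-7-iodo-3-methylocta-1,6-dien-3-ol, via alkenylzirconocene 12 (not isolated)
Conditions: Cp2Zr(H)Cl (2.3 equiv), THF, rt to 40 °C, dark; then I2, THF, −78 °C to 0 °C
Reagents that add atoms: iodine, II
Why: In this hydrozirconation–iodinolysis syn addition of Zr–H to the alkyne is faster than to the hindered vinyl group, the slight excess of reagent equilibrates zirconium to the less hindered methyl-bearing carbon, and iodinolysis with retention fixes the E geometry.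

Step 9
Reactants: 6 triethylsilyl ether of 5; 13 (3S,6E)-7-iodo-3-methylocta-1,6-dien-3-ol
Product: 15 (3S,6E)-9-[(1R,3R,6S)-3-bromo-2,2,6-trimethyl-6-(triethylsilyloxy)cyclohexyl]-3,7-dimethylnona-1,6-dien-3-ol, via B-alkyl-9-BBN adduct 14 (not isolated)
Conditions: 6, 9-BBN dimer, THF, rt to 45 °C; then 3 M aq Cs2CO3, 13, Pd(dppf)Cl2·CH2Cl2 (5 mol %), AsPh3, DMF, rt
Reagents that add atoms: none
Why: In this B-alkyl Suzuki–Miyaura coupling 9-BBN adds anti-Markovnikov to the only alkene of 6, the sp3–sp2 coupling keeps the alkene geometry of 13, and the hindered secondary bromide, the silyl ether and the free alcohol are inert to Pd(dppf) at room temperature.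

Step 10
Reactants: 15 (3S,6E)-9-[(1R,3R,6S)-3-bromo-2,2,6-trimethyl-6-(triethylsilyloxy)cyclohexyl]-3,7-dimethylnona-1,6-dien-3-ol
Product: 16 triethylsilyl ether of the target
Conditions: vanadium-dependent bromoperoxidase (vanadium haloperoxidase class, variant picked from a panel to give diastereomer 16), KBr, H2O2 (1.1 equiv by syringe pump), Na3VO4 (trace), MES buffer pH 6.3–EtOH (3:2), 25 °C
Reagents that add atoms: potassium bromide, [K+].[Br-]
Why: The vanadate(V) site of the haloperoxidase is peroxidised by H2O2 and oxidises bromide to an enzyme-held Br+ equivalent, which passes to the only electron-rich alkene of 15 (the E-trisubstituted C=C; the monosubstituted vinyl group is far less nucleophilic) to give a bromonium ion that the tertiary allylic hydroxyl opens anti at the more substituted carbon. The closest known reaction type is the vanadium bromoperoxidase-catalysed bromonium cyclisation of acyclic terpene alcohols such as nerolidol and nerol, where hydroxyl capture gives bromo-ethers diastereoselectively while achiral Br+ donors give mixtures. The oxane closes in the 6-endo mode through a chair in which Br and the cyclohexylethyl chain are equatorial and the new ring methyl is axial. The relative configuration of CHBr and the O-bearing quaternary carbon follows from stereospecific anti addition to the E-alkene, and their sense relative to the existing carbinol centre, whose methyl and vinyl groups are too alike for substrate control, is set by the face on which the enzyme delivers bromine. Markovnikov polarisation of the bromonium ion (tertiary versus secondary carbon) secures 6-endo over 5-exo closure, and the triethylsilyl ether keeps the cyclohexanol oxygen from a competing 6-exo attack on the same carbon.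

Step 11
Reactants: 16 triethylsilyl ether of the target
Product: 17 (2S,3R,6S)-3-bromo-2-{2-[(1R,3R,6S)-3-bromo-6-hydroxy-2,2,6-trimethylcyclohexyl]ethyl}-2,6-dimethyl-6-vinyloxane (target)
Conditions: HF·pyridine, pyridine, THF, 0 °C to rt
Reagents that add atoms: none
Why: Buffered fluoride-induced desilylation removes the triethylsilyl group without ionising the tertiary allylic ether or eliminating the equatorial secondary bromides, and no stereocentre is involved.

Compound list
1 | (S)-(+)-linalool, (3S)-3,7-dimethylocta-1,6-dien-3-ol | C=C[C@@](C)(O)CCC=C(C)C | starting material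
2 | (S)-linalyl allyldimethylsilyl ether | C=C[C@@](C)(O[Si](C)(C)CC=C)CCC=C(C)C | intermediate
3 | (6S)-2,2,6-trimethyl-6-(4-methylpent-3-en-1-yl)-3,6-dihydro-2H-1,2-oxasiline | C[Si]1(C)CC=C[C@](C)(CCC=C(C)C)O1 | intermediate
4 | bromo(dimethyl)silyl ether of 5 (not isolated) | C=C[C@@H]1C(C)(C)[C@H](Br)CC[C@]1(C)O[Si](C)(C)Br | intermediate
5 | (1S,2R,4R)-4-bromo-1,3,3-trimethyl-2-vinylcyclohexan-1-ol | C=C[C@@H]1C(C)(C)[C@H](Br)CC[C@]1(C)O | intermediate
6 | triethylsilyl ether of 5 | C=C[C@@H]1C(C)(C)[C@H](Br)CC[C@]1(C)O[Si](CC)(CC)CC | intermediate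
7 | secondary ozonide of the trisubstituted alkene of 1 (not isolated) | C=C[C@@](C)(O)CCC1OOC(C)(C)O1 | intermediate
8 | (5S)-5-methyl-5-vinyltetrahydrofuran-2-ol | C=C[C@]1(C)CCC(O)O1 | intermediate
9 | (S)-3-methylhept-1-en-6-yn-3-ol | C=C[C@@](C)(O)CCC#C | intermediate
10 | dilithiated alkynol (not isolated) | C=C[C@@](C)(O[Li])CCC#C[Li] | intermediate
11 | (S)-3-methyloct-1-en-6-yn-3-ol | C=C[C@@](C)(O)CCC#CC | intermediate
12 | (E)-alkenylzirconocene chloride, O-zirconated (not isolated) | C=C[C@@](C)(O[Zr](Cl)(C1C=CC=C1)C1C=CC=C1)CC/C=C(\C)[Zr](Cl)(C1C=CC=C1)C1C=CC=C1 | intermediate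
13 | (3S,6E)-7-iodo-3-methylocta-1,6-dien-3-ol | C=C[C@@](C)(O)CC/C=C(\C)I | intermediate
14 | B-alkyl-9-BBN adduct of 6 (not isolated) | C(C[C@@H]1C(C)(C)[C@H](Br)CC[C@]1(C)O[Si](CC)(CC)CC)B1C2CCCC1CCC2 | intermediate
15 | (3S,6E)-9-[(1R,3R,6S)-3-bromo-2,2,6-trimethyl-6-(triethylsilyloxy)cyclohexyl]-3,7-dimethylnona-1,6-dien-3-ol | C=C[C@@](C)(O)CC/C=C(\C)CC[C@@H]1C(C)(C)[C@H](Br)CC[C@]1(C)O[Si](CC)(CC)CC | intermediate
16 | triethylsilyl ether of the target | C=C[C@]1(C)CC[C@@H](Br)[C@](C)(CC[C@@H]2C(C)(C)[C@H](Br)CC[C@]2(C)O[Si](CC)(CC)CC)O1 | intermediate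
17 | (2S,3R,6S)-3-bromo-2-{2-[(1R,3R,6S)-3-bromo-6-hydroxy-2,2,6-trimethylcyclohexyl]ethyl}-2,6-dimethyl-6-vinyloxane | C=C[C@]1(C)CC[C@@H](Br)[C@](C)(CC[C@@H]2C(C)(C)[C@H](Br)CC[C@]2(C)O)O1 | target

Total step count: 11. Longest linear sequence: 7 (steps 1–4 then 9–11, or steps 5–8 then 9–11).

Steps most likely to fail

First, step 3 (Proposed new method).
- **What may go wrong:** bromine may transfer to the allylsiloxane alkene (bromodesilylation). The siloxane oxygen may capture the bromonium ion. The acid-sensitive tertiary allylic siloxane may undergo 1,4-elimination. Equilibration of the two bromonium faces may be incomplete, which would erode control at CHBr.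
- **Fallback:** it uses known chemistry, sets out from 3 and comes back at 6.
- Methyllithium opens the Si–O bond, and the alkoxide is trapped with TESOTf to give (2Z,4S)-4,8-dimethyl-4-(triethylsilyloxy)-1-(trimethylsilyl)nona-2,7-diene F1.
- Shi epoxidation with the D-fructose-derived ketone gives the (7R)-epoxide F2.
- An Et2AlCl-promoted, epoxide-initiated and allylsilane-terminated cyclisation gives the equatorial secondary alcohol (1R,3R,4S)-2,2,4-trimethyl-4-(triethylsilyloxy)-3-vinylcyclohexan-1-ol F3.
- Dess–Martin oxidation gives the ketone F4, and L-Selectride gives the axial alcohol F5.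
- Appel-type bromination with inversion (CBr4, tri-n-octylphosphine, toluene, heat) then gives 6.

Second, step 10.
- **What may go wrong:** the bulky, lipophilic substrate may not bind, so the enzyme releases free hypobromite. Facial selectivity would then be lost. Closure may also drift to the 5-exo mode, or water may capture the bromonium ion.
- **Fallback:** it sets out from 15 and comes back at 16.
- Shi epoxidation with the D-fructose-derived ketone sets both alkene carbons by catalyst control and gives the (6R,7R)-epoxy alcohol F6.
- CSA-catalysed opening by the tertiary hydroxyl at the tertiary epoxide carbon forms the same C–O bond with inversion and gives the oxane with an equatorial secondary alcohol F7.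
- Dess–Martin oxidation gives the oxan-3-one F8, and L-Selectride attacks from the equatorial side to give the axial alcohol F9.
- Bromination with inversion (CBr4, tri-n-octylphosphine) gives 16.

Third, step 8.
- **What may go wrong:** regiocontrol of the Zr–H addition to the nearly unbiased dialkyl alkyne may be incomplete. The excess reagent needed for equilibration may also hydrozirconate the vinyl group.
- **Fallback:** it sets out from 8 and comes back at 15.
- Ramirez olefination (CBr4, PPh3, Zn) gives (S)-7,7-dibromo-3-methylhepta-1,6-dien-3-ol F10.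
- Pd-catalysed trans-selective monoalkylation with the borane 14 replaces only the bromine trans to the chain and gives the (Z)-bromoalkene F11.
- Negishi methylation with retention (Me2Zn, Pd(PtBu3)2) gives 15.

Further compounds
F1 | step 3 | (2Z,4S)-4,8-dimethyl-4-(triethylsilyloxy)-1-(trimethylsilyl)nona-2,7-diene | C[Si](C)(C)C/C=C\[C@](C)(CCC=C(C)C)O[Si](CC)(CC)CC
F2 | step 3 | (2Z,4S,7R)-7,8-epoxy-4,8-dimethyl-4-(triethylsilyloxy)-1-(trimethylsilyl)non-2-ene | C[Si](C)(C)C/C=C\[C@](C)(CC[C@H]1OC1(C)C)O[Si](CC)(CC)CC
F3 | step 3 | (1R,3R,4S)-2,2,4-trimethyl-4-(triethylsilyloxy)-3-vinylcyclohexan-1-ol | C=C[C@@H]1C(C)(C)[C@H](O)CC[C@]1(C)O[Si](CC)(CC)CC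
F4 | step 3 | (3R,4S)-2,2,4-trimethyl-4-(triethylsilyloxy)-3-vinylcyclohexan-1-one | C=C[C@@H]1C(C)(C)C(=O)CC[C@]1(C)O[Si](CC)(CC)CC
F5 | step 3 | (1S,3R,4S)-2,2,4-trimethyl-4-(triethylsilyloxy)-3-vinylcyclohexan-1-ol | C=C[C@@H]1C(C)(C)[C@@H](O)CC[C@]1(C)O[Si](CC)(CC)CC
F6 | step 10 | (6R,7R)-epoxide of 15 | C=C[C@@](C)(O)CC[C@H]1O[C@]1(C)CC[C@@H]2C(C)(C)[C@H](Br)CC[C@]2(C)O[Si](CC)(CC)CC
F7 | step 10 | oxane with equatorial 3-hydroxyl in place of bromine (otherwise as 16) | C=C[C@]1(C)CC[C@@H](O)[C@](C)(CC[C@@H]2C(C)(C)[C@H](Br)CC[C@]2(C)O[Si](CC)(CC)CC)O1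
F8 | step 10 | oxan-3-one derived from F7 | C=C[C@]1(C)CCC(=O)[C@](C)(CC[C@@H]2C(C)(C)[C@H](Br)CC[C@]2(C)O[Si](CC)(CC)CC)O1
F9 | step 10 | oxane with axial 3-hydroxyl (3-epimer of F7) | C=C[C@]1(C)CC[C@H](O)[C@](C)(CC[C@@H]2C(C)(C)[C@H](Br)CC[C@]2(C)O[Si](CC)(CC)CC)O1
F10 | step 8 | (S)-7,7-dibromo-3-methylhepta-1,6-dien-3-ol | C=C[C@@](C)(O)CCC=C(Br)Br
F11 | step 8 | (Z)-7-bromo analogue of 15 (Br in place of the alkene methyl) | C=C[C@@](C)(O)CC/C=C(\Br)CC[C@@H]1C(C)(C)[C@H](Br)CC[C@]1(C)O[Si](CC)(CC)CC
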